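**Plan**
1. Retrosynthetic cuts: the two amide C–N bonds (dienoyl amide on C2, amide to the aminocyclopentenone), the C6″=C7″ alkene of the trienoyl arm (Horner–Wadsworth–Emmons at a C4 aldehyde), the epoxide (from a C5=C6 enone), the C2=C3 unsaturation (from a saturated α-amido ketone) and, last, the ring bond C4–C5.
2. Enabling feature: C1(=O)–C2(N)–C3–C4(O) of the epoxycyclohexenone ring is the aspartic acid backbone, its two carboxyl carbons being C1 and C4 and its amine already on C2; C5–C6 is an ethynyl unit, so a Z-β-iodoenone on C1 can add through C5 to a C4 ketone.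
3. Forward, core: L-aspartate 1 → silyloxymethyl ketone from the side-chain carboxyl (masked as a ketal) → ethynyl ketone from the α-carboxyl → Z-iodoenone → Ni/Cr ring closure, the only ring formed in the route (the cyclopentenone is bought as cyclopentane-1,3-dione).
4. Forward, assembly: Boc → dienoyl amide, hydroxyl-directed epoxidation, dehydrogenation to the enamide, unmasking and oxidation of the C4 arm, triene by HWE, final amide.
5. Stereochemistry: C2 of L-aspartate controls C4 in the ring closure and is then planarised; the C4 hydroxyl directs the epoxide (C5, C6); C6′ comes from an Evans methylation; alkene geometry comes from anti hydroiodination (Z) and Wittig/HWE olefinations (E).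

Key step: step 8

Numbering: ring atoms as in the target core (C1 ketone, C2 nitrogen-bearing carbon, C3, C4 carbinol carbon, C5 and C6 epoxide carbons); dienoyl chain C1′–C10′; trienoyl chain C1″–C7″; TBDPS = tert-butyldiphenylsilyl.
Assumption: the ring closure of step 8 is taken to place the C4 hydroxyl trans to the C2 carbamate; if the cis isomer dominated, the same chemistry would be run from the D-configured ester, because C2 is erased in step 21.
Assumption: the aminocyclopentenone unit is handled as its 2-amino-3-hydroxycyclopent-2-enone tautomer, as drawn in the target.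

**Core, steps 1–8**

Step 1
Reactants: 1 N-Boc-L-aspartic acid 1-methyl ester
Product: 3 methyl (2S)-2-(tert-butoxycarbonylamino)-5-diazo-4-oxopentanoate, via mixed isobutyl carbonic anhydride 2 (not isolated)
Conditions: i-BuOCOCl, N-methylmorpholine, THF, −15 °C; then Me3SiCHN2 (hexanes), MeCN, 0 °C → rt
Reagents that add atoms: (trimethylsilyl)diazomethane, C[Si](C)(C)C=[N+]=[N-]
Why: Activation of the free side-chain carboxyl as the mixed anhydride and C-acylation of the silyl diazomethane (Arndt–Eistert-type diazoketone synthesis) leaves the α-ester, the carbamate and the stereocentre untouched, the silyl group leaving with the carbonate.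

Step 2
Reactants: 3 diazoketone
Product: 6 methyl (2S)-2-(tert-butoxycarbonylamino)-5-hydroxy-4,4-dimethoxypentanoate, via trifluoroacetoxymethyl ketone 4 (not isolated), via hydroxymethyl ketone 5 (not isolated)
Conditions: CF3CO2H (1.05 equiv), CH2Cl2, −20 → 0 °C; then MeOH, HC(OMe)3, camphorsulfonic acid (5 mol %), rt; Et3N before concentration
Reagents that add atoms: trifluoroacetic acid, OC(=O)C(F)(F)F (the C5 oxygen); trimethyl orthoformate, COC(OC)OC, and methanol, CO (the two methoxy groups)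
Why: Protonation of the diazoketone, loss of N2 and capture by trifluoroacetate (acidolysis of a diazoketone, with no metal carbenoid and hence no N–H insertion to a 4-oxoproline) is followed in the same flask by methanolysis of the labile ester and ketalisation, so the C4 ketone is masked before any Grignard reagent is used, while the stoichiometric acid at low temperature should spare the Boc group.

Step 3
Reactants: 6 hydroxy ketal
Product: 7 methyl (2S)-2-(tert-butoxycarbonylamino)-5-[(tert-butyldiphenylsilyl)oxy]-4,4-dimethoxypentanoate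
Conditions: TBDPSCl, imidazole, 4-(dimethylamino)pyridine (cat.), DMF, rt
Reagents that add atoms: tert-butyl(chloro)diphenylsilane, CC(C)(C)[Si](Cl)(c1ccccc1)c1ccccc1
Why: Silylation of the primary alcohol gives an ether that should survive the acids of steps 6, 7 and 19 and the bases of steps 4, 5 and 20, yet be removable with buffered fluoride.

Step 4
Reactants: 7 silyl ether methyl ester
Product: 8 tert-butyl N-[(2S)-5-[(tert-butyldiphenylsilyl)oxy]-4,4-dimethoxy-1-[methoxy(methyl)amino]-1-oxopentan-2-yl]carbamate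
Conditions: MeNH(OMe)·HCl, i-PrMgCl, THF, −20 → 0 °C
Reagents that add atoms: N,O-dimethylhydroxylamine hydrochloride, CNOC.Cl
Why: Direct aminolysis of the methyl ester by the chloromagnesium amide (Weinreb amide formation from an ester) is selective because the carbamate is deprotonated first, which protects the α-stereocentre from enolisation.

Step 5
Reactants: 8 Weinreb amide; 9 ethynylmagnesium bromide
Product: 10 tert-butyl N-[(4S)-7-[(tert-butyldiphenylsilyl)oxy]-6,6-dimethoxy-3-oxohept-1-yn-4-yl]carbamate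
Conditions: HC≡CMgBr (4 equiv), THF, −78 → 0 °C; inverse quench into cold aq. NaHSO4
Reagents that add atoms: none
Why: In this Weinreb ketone synthesis the chelated tetrahedral adduct stops after one addition and releases the ethynyl ketone only on quenching, the ketal keeps the second carbonyl out of reach, and the acidic inverse quench keeps the liberated hydroxylamine from adding to the ynone.

Step 6
Reactants: 10 ynone ketal
Product: 11 tert-butyl N-[(4S)-7-[(tert-butyldiphenylsilyl)oxy]-3,6-dioxohept-1-yn-4-yl]carbamate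
Conditions: p-TsOH·H2O (10 mol %), acetone–H2O (20:1), rt
Reagents that add atoms: water, O
Why: Acid-catalysed ketal hydrolysis is done at the ynone stage because the ynone tolerates catalytic acid better than the Z-iodoenone, and the Boc group and silyl ether should be stable to it.

Step 7
Reactants: 11 keto ynone
Product: 12 tert-butyl N-[(1Z,4S)-7-[(tert-butyldiphenylsilyl)oxy]-1-iodo-3,6-dioxohept-1-en-4-yl]carbamate
Conditions: NaI (1.5 equiv), AcOH, rt, dark; aq. Na2S2O3/NaHCO3 work-up
Reagents that add atoms: sodium iodide, [Na+].[I-]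
Why: Conjugate addition of iodide to the protonated ynone with anti protonation (hydroiodination of an ynone) gives the kinetic Z-β-iodoenone, a short reaction time in the dark limits Z→E isomerisation, and the isolated C4 ketone is inert.

Step 8
Reactants: 12 Z-iodoenone
Product: 14 tert-butyl N-[(1S,5S)-5-[[(tert-butyldiphenylsilyl)oxy]methyl]-5-hydroxy-2-oxocyclohex-3-en-1-yl]carbamate (hydroxyl trans to the carbamate), via alkenylchromium dichloride 13 (not isolated)
Conditions: CrCl2 (5 equiv), NiCl2 (2 mol %), degassed DMF, 0.01 M, rt; aq. NH4Cl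
Reagents that add atoms: none
Why: Divalent chromium, helped by zerovalent nickel that forms from NiCl2, inserts into the C–I bond and transmetalates, converts the Z-iodoenone into the trivalent alkenylchromium species 13 with retention of alkene geometry, and its carbon C5 adds to the C4 ketone to give the tertiary carbinol after hydrolysis of the chromium alkoxide (intramolecular Nozaki–Hiyama–Kishi reaction). The closest known reactions are Ni/Cr-mediated cyclisations of alkenyl iodides onto ketones and Ni/Cr couplings of β-iodoenones with aldehydes. The cyclohexenone ring closes in a 6-exo-trig mode at the C4 carbonyl, which is possible only because the Z alkene holds C5 beside C4 and which is helped by the electron-withdrawing α-silyloxy group. The new stereocentre C4 is controlled by the aspartate-derived C2: in the chair-like closure the carbamate on C2 and the bulky silyloxymethyl arm on C4 should both be pseudo-equatorial, so the chromium-bound oxygen is pseudo-axial and the hydroxyl ends trans to the carbamate. The step needs chemoselective addition to the isolated ketone in the presence of the enone carbonyl and the carbamate, which the non-basic alkenylchromium reagent and the ring size secure, and it needs this relative configuration, which is checked and purified here because C4 alone carries the configuration of the core once C2 is planarised.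

**Dienoic acid, steps 9–14**

Step 9
Reactants: 15 (R)-4-benzyl-1,3-oxazolidin-2-one; 16 hexanoyl chloride
Product: 17 (4R)-4-benzyl-3-hexanoyl-1,3-oxazolidin-2-one
Conditions: n-BuLi, THF, −78 °C; then 16, −78 → 0 °C
Reagents that add atoms: none
Why: N-Acylation of the lithiated oxazolidinone is the standard entry to an Evans imide.

Step 10
Reactants: 17 hexanoyl imide
Product: 18 (4R)-4-benzyl-3-[(2R)-2-methylhexanoyl]-1,3-oxazolidin-2-one
Conditions: NaN(SiMe3)2, THF, −78 °C; MeI, −78 → −40 °C
Reagents that add atoms: iodomethane, CI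
Why: In this Evans alkylation the chelated Z-enolate is methylated on the face opposite the benzyl group, which for the (R)-auxiliary sets the 2R centre (C6′ of the target), and the minor diastereomer is removable by chromatography.

Step 11
Reactants: 18 methylated imide
Product: 19 (2R)-2-methylhexan-1-ol
Conditions: LiBH4, Et2O, H2O (1 equiv), 0 °C
Reagents that add atoms: none
Why: Reductive cleavage of the imide with LiBH4 releases the alcohol without touching the stereocentre and returns the auxiliary.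

Step 12
Reactants: 19 (2R)-2-methylhexan-1-ol; 20 2-(triphenylphosphoranylidene)propanal
Product: 22 (2E,4R)-2,4-dimethyloct-2-enal, via (2R)-2-methylhexanal 21 (not isolated)
Conditions: PhI(OAc)2, TEMPO (10 mol %), CH2Cl2, rt; aq. NaHCO3 wash; then 20, toluene, 80 °C
Reagents that add atoms: none
Why: Oxoammonium-catalysed oxidation gives the volatile α-branched aldehyde under non-epimerising conditions and the stabilised formyl ylide converts it in solution into the E-trisubstituted enal (Wittig reaction).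

Step 13
Reactants: 22 enal; 23 triethyl phosphonoacetate
Product: 24 ethyl (2E,4E,6R)-4,6-dimethyldeca-2,4-dienoate
Conditions: NaH, THF, 0 °C; then 22, 0 °C → rt
Reagents that add atoms: none
Why: The Horner–Wadsworth–Emmons reaction of a stabilised phosphonate with an enal gives the 2E alkene, and the remote stereocentre is not acidic under these conditions.

Step 14
Reactants: 24 ethyl dienoate
Product: 25 (2E,4E,6R)-4,6-dimethyldeca-2,4-dienoic acid
Conditions: LiOH, THF–MeOH–H2O, rt; then 1 M HCl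
Reagents that add atoms: lithium hydroxide, [Li+].[OH-]
Why: Saponification of the dienoate is unproblematic because no stereocentre or alkene is base-labile here.

**Lower-chain reagents, steps 15–18**

Step 15
Reactants: 26 allyl (2E,4E)-hexa-2,4-dienoate (allyl sorbate)
Product: 27 allyl (2E,4E)-6-bromohexa-2,4-dienoate
Conditions: N-bromosuccinimide, (PhCO2)2 (5 mol %), PhCl, 85 °C
Reagents that add atoms: N-bromosuccinimide, O=C1CCC(=O)N1Br
Why: Wohl–Ziegler bromination takes the terminal methyl hydrogen because the resulting radical is conjugated with the dienoate, whereas the allyl ester CH2 is far less activated.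

Step 16
Reactants: 27 bromide
Product: 28 allyl (2E,4E)-6-(diethoxyphosphoryl)hexa-2,4-dienoate
Conditions: P(OEt)3, neat, 120 °C
Reagents that add atoms: triethyl phosphite, CCOP(OCC)OCC
Why: The Michaelis–Arbuzov reaction of a primary allylic bromide gives the vinylogous phosphonate with loss of bromoethane.

Step 17
Reactants: 29 cyclopentane-1,3-dione
Product: 30 2-(hydroxyimino)cyclopentane-1,3-dione
Conditions: NaNO2, aq. HCl, 0 °C
Reagents that add atoms: sodium nitrite, [Na+].[O-]N=O
Why: Nitrosation of the doubly activated C2 methylene gives the oxime tautomer, the usual way to place nitrogen on C2 of a cyclic 1,3-dione.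

Step 18
Reactants: 30 oxime
Product: 31 2-amino-3-hydroxycyclopent-2-en-1-one hydrochloride
Conditions: H2 (1 atm), Pd/C, EtOH, HCl (1.1 equiv), rt
Reagents that add atoms: hydrogen chloride, Cl
Why: Catalytic hydrogenation of the oxime in acid gives the amine, which is trapped as its hydrochloride so that the aminodione cannot self-condense.

**Assembly, steps 19–26**

Step 19
Reactants: 14 cyclohexenone carbamate; 25 dienoic acid
Product: 33 (2E,4E,6R)-N-[(1S,5S)-5-[[(tert-butyldiphenylsilyl)oxy]methyl]-5-hydroxy-2-oxocyclohex-3-en-1-yl]-4,6-dimethyldeca-2,4-dienamide, via ammonium trifluoroacetate 32 (not isolated)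
Conditions: CF3CO2H–CH2Cl2 (1:4), 0 °C; evaporate; then 25, EDC·HCl, HOBt, i-Pr2NEt, CH2Cl2, 0 °C → rt
Reagents that add atoms: none
Why: Boc acidolysis is done before the epoxide exists, the TBDPS ether and the electron-poor tertiary allylic alcohol should tolerate the acid, and the α-amino ketone is kept as its salt until it meets the HOBt ester (carbodiimide amide coupling), which limits self-condensation.

Step 20
Reactants: 33 enone amide
Product: 34 (2E,4E,6R)-N-[(1S,3S,5R,6R)-5-[[(tert-butyldiphenylsilyl)oxy]methyl]-5-hydroxy-2-oxo-7-oxabicyclo[4.1.0]heptan-3-yl]-4,6-dimethyldeca-2,4-dienamide (epoxide cis to the hydroxyl)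
Conditions: t-BuOOH (decane), BnMe3NOH (cat.), THF, 0 °C
Reagents that add atoms: tert-butyl hydroperoxide, CC(C)(C)OO
Why: In this Weitz–Scheffer epoxidation the hydroperoxide should attack C5 of the enone on the face of the free C4 hydroxyl (hydrogen-bonded delivery), which is also the face opposite the bulky pseudo-equatorial silyloxymethyl group, the dienamide is too poor an acceptor to compete, and any base-induced epimerisation at C2 is without consequence because C2 is planarised in step 21.

Step 21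
Reactants: 34 epoxy ketone amide
Product: 37 (2E,4E,6R)-N-[(1S,5R,6R)-5-[[(tert-butyldiphenylsilyl)oxy]methyl]-5-hydroxy-2-oxo-7-oxabicyclo[4.1.0]hept-3-en-3-yl]-4,6-dimethyldeca-2,4-dienamide, via N-chloro amide 35 (not isolated), via N-acylimine 36 (not isolated)
Conditions: t-BuOCl (1.1 equiv), CH2Cl2, −20 °C, dark; then DABCO (2.5 equiv), −20 °C → rt
Reagents that add atoms: none
Why: N-Chlorination followed by base-induced loss of HCl across N–C2 (the dehydroamino acid protocol applied to an α-amido ketone) gives the N-acylimine, which tautomerises through C3–H to the enamide conjugated with the C1 ketone, and chlorination at C2 through the enol would reach the same imine.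

Step 22
Reactants: 37 enamide silyl ether
Product: 38 (2E,4E,6R)-N-[(1S,5R,6R)-5-hydroxy-5-(hydroxymethyl)-2-oxo-7-oxabicyclo[4.1.0]hept-3-en-3-yl]-4,6-dimethyldeca-2,4-dienamide
Conditions: Bu4NF, AcOH (1:1), THF, 0 °C → rt
Reagents that add atoms: none
Why: Fluoride desilylation buffered with acetic acid removes the TBDPS group at near-neutral pH, which the epoxy enone and the enamide should tolerate.

Step 23
Reactants: 38 diol
Product: 39 (2E,4E,6R)-N-[(1S,5S,6R)-5-formyl-5-hydroxy-2-oxo-7-oxabicyclo[4.1.0]hept-3-en-3-yl]-4,6-dimethyldeca-2,4-dienamide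
Conditions: SO3·pyridine, DMSO, i-Pr2NEt, CH2Cl2, 0 °C; used crude
Reagents that add atoms: none
Why: Parikh–Doering oxidation converts the primary alcohol into the aldehyde without touching the tertiary alcohol and without the glycol cleavage that iodine-based oxidants could cause on this 1,2-diol, and the aldehyde has no α-hydrogen to epimerise.

Step 24
Reactants: 39 α-hydroxy aldehyde; 28 dienyl phosphonate
Product: 40 (2E,4E,6R)-N-[(1S,5S,6R)-5-[(1E,3E,5E)-7-(allyloxy)-7-oxohepta-1,3,5-trienyl]-5-hydroxy-2-oxo-7-oxabicyclo[4.1.0]hept-3-en-3-yl]-4,6-dimethyldeca-2,4-dienamide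
Conditions: 28 (3 equiv), LiN(SiMe3)2 (3 equiv), THF, −78 °C; then 39, −78 → −30 °C
Reagents that add atoms: none
Why: The vinylogous Horner–Wadsworth–Emmons reaction of the lithiated sorbate phosphonate with the aldehyde forms the C6″=C7″ bond with the E geometry expected for stabilised phosphonates, the excess anion absorbs the acidic O–H and N–H, and the syn epoxy alkoxide cannot undergo Payne rearrangement.

Step 25
Reactants: 40 allyl trienoate
Product: 41 (2E,4E,6E)-7-[(1S,5S,6R)-3-[[(2E,4E,6R)-4,6-dimethyldeca-2,4-dienoyl]amino]-5-hydroxy-4-oxo-7-oxabicyclo[4.1.0]hept-2-en-5-yl]hepta-2,4,6-trienoic acid (bicycle numbered as in 40)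
Conditions: Pd(PPh3)4 (5 mol %), PhNHMe, THF, rt, dark
Reagents that add atoms: none
Why: Allyl transfer to N-methylaniline catalysed by zerovalent palladium (Tsuji–Trost deallylation) frees the acid under neutral conditions, so no hydroxide meets the base-labile epoxy enone.

Step 26
Reactants: 41 trienoic acid; 31 aminocyclopentenone hydrochloride
Product: 42 (2E,4E,6R)-N-[(1S,5S,6R)-5-hydroxy-5-[(1E,3E,5E)-7-[(2-hydroxy-5-oxocyclopent-1-en-1-yl)amino]-7-oxohepta-1,3,5-trienyl]-2-oxo-7-oxabicyclo[4.1.0]hept-3-en-3-yl]-4,6-dimethyldeca-2,4-dienamide (target)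
Conditions: EDC·HCl, HOBt, i-Pr2NEt, DMF, 0 °C → rt
Reagents that add atoms: none
Why: Carbodiimide coupling through the HOBt ester acylates the amine of 31 (any enol ester formed first should migrate to nitrogen), while the tertiary alcohol and the enamide N–H are too hindered or too weakly nucleophilic to compete.

**Compound list**
1 | N-Boc-L-aspartic acid 1-methyl ester | COC(=O)[C@H](CC(=O)O)NC(=O)OC(C)(C)C | starting material
2 | mixed isobutyl carbonic anhydride of 1 | COC(=O)[C@H](CC(=O)OC(=O)OCC(C)C)NC(=O)OC(C)(C)C | intermediate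
3 | methyl (2S)-2-(tert-butoxycarbonylamino)-5-diazo-4-oxopentanoate | COC(=O)[C@H](CC(=O)C=[N+]=[N-])NC(=O)OC(C)(C)C | intermediate
4 | methyl (2S)-2-(tert-butoxycarbonylamino)-4-oxo-5-(trifluoroacetoxy)pentanoate | COC(=O)[C@H](CC(=O)COC(=O)C(F)(F)F)NC(=O)OC(C)(C)C | intermediate
5 | methyl (2S)-2-(tert-butoxycarbonylamino)-5-hydroxy-4-oxopentanoate | COC(=O)[C@H](CC(=O)CO)NC(=O)OC(C)(C)C | intermediate
6 | methyl (2S)-2-(tert-butoxycarbonylamino)-5-hydroxy-4,4-dimethoxypentanoate | COC(=O)[C@H](CC(OC)(OC)CO)NC(=O)OC(C)(C)C | intermediate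
7 | methyl (2S)-2-(tert-butoxycarbonylamino)-5-[(tert-butyldiphenylsilyl)oxy]-4,4-dimethoxypentanoate | COC(=O)[C@H](CC(OC)(OC)CO[Si](c1ccccc1)(c1ccccc1)C(C)(C)C)NC(=O)OC(C)(C)C | intermediate
8 | tert-butyl N-[(2S)-5-[(tert-butyldiphenylsilyl)oxy]-4,4-dimethoxy-1-[methoxy(methyl)amino]-1-oxopentan-2-yl]carbamate | CON(C)C(=O)[C@H](CC(OC)(OC)CO[Si](c1ccccc1)(c1ccccc1)C(C)(C)C)NC(=O)OC(C)(C)C | intermediate
9 | ethynylmagnesium bromide | C#C[Mg]Br | starting material
10 | tert-butyl N-[(4S)-7-[(tert-butyldiphenylsilyl)oxy]-6,6-dimethoxy-3-oxohept-1-yn-4-yl]carbamate | C#CC(=O)[C@H](CC(OC)(OC)CO[Si](c1ccccc1)(c1ccccc1)C(C)(C)C)NC(=O)OC(C)(C)C | intermediate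
11 | tert-butyl N-[(4S)-7-[(tert-butyldiphenylsilyl)oxy]-3,6-dioxohept-1-yn-4-yl]carbamate | C#CC(=O)[C@H](CC(=O)CO[Si](c1ccccc1)(c1ccccc1)C(C)(C)C)NC(=O)OC(C)(C)C | intermediate
12 | tert-butyl N-[(1Z,4S)-7-[(tert-butyldiphenylsilyl)oxy]-1-iodo-3,6-dioxohept-1-en-4-yl]carbamate | I/C=C\C(=O)[C@H](CC(=O)CO[Si](c1ccccc1)(c1ccccc1)C(C)(C)C)NC(=O)OC(C)(C)C | intermediate
13 | alkenylchromium dichloride derived from 12 (Z) | Cl[Cr](Cl)/C=C\C(=O)[C@H](CC(=O)CO[Si](c1ccccc1)(c1ccccc1)C(C)(C)C)NC(=O)OC(C)(C)C | intermediate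
14 | tert-butyl N-[(1S,5S)-5-[[(tert-butyldiphenylsilyl)oxy]methyl]-5-hydroxy-2-oxocyclohex-3-en-1-yl]carbamate | CC(C)(C)OC(=O)N[C@H]1C[C@@](O)(CO[Si](c2ccccc2)(c2ccccc2)C(C)(C)C)C=CC1=O | intermediate
15 | (R)-4-benzyl-1,3-oxazolidin-2-one | O=C1N[C@H](Cc2ccccc2)CO1 | starting material
16 | hexanoyl chloride | CCCCCC(=O)Cl | starting material
17 | (4R)-4-benzyl-3-hexanoyl-1,3-oxazolidin-2-one | CCCCCC(=O)N1[C@H](Cc2ccccc2)COC1=O | intermediate
18 | (4R)-4-benzyl-3-[(2R)-2-methylhexanoyl]-1,3-oxazolidin-2-one | CCCC[C@@H](C)C(=O)N1[C@H](Cc2ccccc2)COC1=O | intermediate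
19 | (2R)-2-methylhexan-1-ol | CCCC[C@@H](C)CO | intermediate
20 | 2-(triphenylphosphoranylidene)propanal | CC(C=O)=P(c1ccccc1)(c1ccccc1)c1ccccc1 | starting material
21 | (2R)-2-methylhexanal | CCCC[C@@H](C)C=O | intermediate
22 | (2E,4R)-2,4-dimethyloct-2-enal | CCCC[C@@H](C)/C=C(\C)C=O | intermediate
23 | triethyl phosphonoacetate | CCOC(=O)CP(=O)(OCC)OCC | starting material
24 | ethyl (2E,4E,6R)-4,6-dimethyldeca-2,4-dienoate | CCCC[C@@H](C)/C=C(C)/C=C/C(=O)OCC | intermediate
25 | (2E,4E,6R)-4,6-dimethyldeca-2,4-dienoic acid | CCCC[C@@H](C)/C=C(C)/C=C/C(=O)O | intermediate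
26 | allyl (2E,4E)-hexa-2,4-dienoate | C/C=C/C=C/C(=O)OCC=C | starting material
27 | allyl (2E,4E)-6-bromohexa-2,4-dienoate | BrC/C=C/C=C/C(=O)OCC=C | intermediate
28 | allyl (2E,4E)-6-(diethoxyphosphoryl)hexa-2,4-dienoate | CCOP(=O)(OCC)C/C=C/C=C/C(=O)OCC=C | intermediate
29 | cyclopentane-1,3-dione | O=C1CCC(=O)C1 | starting material
30 | 2-(hydroxyimino)cyclopentane-1,3-dione | ON=C1C(=O)CCC1=O | intermediate
31 | 2-amino-3-hydroxycyclopent-2-en-1-one hydrochloride | NC1=C(O)CCC1=O.Cl | intermediate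
32 | (1S,5S)-5-[[(tert-butyldiphenylsilyl)oxy]methyl]-5-hydroxy-2-oxocyclohex-3-en-1-ylammonium trifluoroacetate | N[C@H]1C[C@@](O)(CO[Si](c2ccccc2)(c2ccccc2)C(C)(C)C)C=CC1=O.OC(=O)C(F)(F)F | intermediate
33 | (2E,4E,6R)-N-[(1S,5S)-5-[[(tert-butyldiphenylsilyl)oxy]methyl]-5-hydroxy-2-oxocyclohex-3-en-1-yl]-4,6-dimethyldeca-2,4-dienamide | CCCC[C@@H](C)/C=C(C)/C=C/C(=O)N[C@H]1C[C@@](O)(CO[Si](c2ccccc2)(c2ccccc2)C(C)(C)C)C=CC1=O | intermediate
34 | (2E,4E,6R)-N-[(1S,3S,5R,6R)-5-[[(tert-butyldiphenylsilyl)oxy]methyl]-5-hydroxy-2-oxo-7-oxabicyclo[4.1.0]heptan-3-yl]-4,6-dimethyldeca-2,4-dienamide | CCCC[C@@H](C)/C=C(C)/C=C/C(=O)N[C@H]1C[C@@](O)(CO[Si](c3ccccc3)(c3ccccc3)C(C)(C)C)[C@@H]2O[C@@H]2C1=O | intermediate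
35 | N-chloro derivative of amide 34 | CCCC[C@@H](C)/C=C(C)/C=C/C(=O)N(Cl)[C@H]1C[C@@](O)(CO[Si](c3ccccc3)(c3ccccc3)C(C)(C)C)[C@@H]2O[C@@H]2C1=O | intermediate
36 | (2E,4E,6R)-N-[(1S,5R,6R)-5-[[(tert-butyldiphenylsilyl)oxy]methyl]-5-hydroxy-2-oxo-7-oxabicyclo[4.1.0]heptan-3-ylidene]-4,6-dimethyldeca-2,4-dienamide | CCCC[C@@H](C)/C=C(C)/C=C/C(=O)N=C1C[C@@](O)(CO[Si](c3ccccc3)(c3ccccc3)C(C)(C)C)[C@@H]2O[C@@H]2C1=O | intermediate
37 | (2E,4E,6R)-N-[(1S,5R,6R)-5-[[(tert-butyldiphenylsilyl)oxy]methyl]-5-hydroxy-2-oxo-7-oxabicyclo[4.1.0]hept-3-en-3-yl]-4,6-dimethyldeca-2,4-dienamide | CCCC[C@@H](C)/C=C(C)/C=C/C(=O)NC1=C[C@@](O)(CO[Si](c3ccccc3)(c3ccccc3)C(C)(C)C)[C@@H]2O[C@@H]2C1=O | intermediate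
38 | (2E,4E,6R)-N-[(1S,5R,6R)-5-hydroxy-5-(hydroxymethyl)-2-oxo-7-oxabicyclo[4.1.0]hept-3-en-3-yl]-4,6-dimethyldeca-2,4-dienamide | CCCC[C@@H](C)/C=C(C)/C=C/C(=O)NC1=C[C@@](O)(CO)[C@@H]2O[C@@H]2C1=O | intermediate
39 | (2E,4E,6R)-N-[(1S,5S,6R)-5-formyl-5-hydroxy-2-oxo-7-oxabicyclo[4.1.0]hept-3-en-3-yl]-4,6-dimethyldeca-2,4-dienamide | CCCC[C@@H](C)/C=C(C)/C=C/C(=O)NC1=C[C@@](O)(C=O)[C@@H]2O[C@@H]2C1=O | intermediate
40 | (2E,4E,6R)-N-[(1S,5S,6R)-5-[(1E,3E,5E)-7-(allyloxy)-7-oxohepta-1,3,5-trienyl]-5-hydroxy-2-oxo-7-oxabicyclo[4.1.0]hept-3-en-3-yl]-4,6-dimethyldeca-2,4-dienamide | CCCC[C@@H](C)/C=C(C)/C=C/C(=O)NC1=C[C@@](O)(/C=C/C=C/C=C/C(=O)OCC=C)[C@@H]2O[C@@H]2C1=O | intermediate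
41 | (2E,4E,6E)-7-[(1S,5S,6R)-3-[[(2E,4E,6R)-4,6-dimethyldeca-2,4-dienoyl]amino]-5-hydroxy-4-oxo-7-oxabicyclo[4.1.0]hept-2-en-5-yl]hepta-2,4,6-trienoic acid (bicycle numbered as in 40) | CCCC[C@@H](C)/C=C(C)/C=C/C(=O)NC1=C[C@@](O)(/C=C/C=C/C=C/C(=O)O)[C@@H]2O[C@@H]2C1=O | intermediate
42 | (2E,4E,6R)-N-[(1S,5S,6R)-5-hydroxy-5-[(1E,3E,5E)-7-[(2-hydroxy-5-oxocyclopent-1-en-1-yl)amino]-7-oxohepta-1,3,5-trienyl]-2-oxo-7-oxabicyclo[4.1.0]hept-3-en-3-yl]-4,6-dimethyldeca-2,4-dienamide | CCCC[C@@H](C)/C=C(C)/C=C/C(=O)NC1=C[C@@](O)(/C=C/C=C/C=C/C(=O)NC2=C(O)CCC2=O)[C@@H]2O[C@@H]2C1=O | target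

**Step count and risks**
Total step count: 26. Longest linear sequence: 16 steps (steps 1–8 and 19–26, from 1).

Step 8. The alkenylchromium species may be protonated, or the iodoenone may lose its Z geometry, before C5 reaches the hindered ketone, and the facial selectivity at C4 may be poor. The fallback replaces the Ni/Cr closure by ring-closing metathesis and sets out from Weinreb amide 8. p-TsOH in wet acetone removes the ketal and gives tert-butyl N-[(2S)-5-[(tert-butyldiphenylsilyl)oxy]-1-[methoxy(methyl)amino]-1,4-dioxopentan-2-yl]carbamate F1. Excess CH2=CHMgBr (THF, −78 → 0 °C, cold acidic quench) adds to both the ketone and the amide and gives the divinyl hydroxy enone tert-butyl N-[(4S)-6-[[(tert-butyldiphenylsilyl)oxy]methyl]-6-hydroxy-3-oxoocta-1,7-dien-4-yl]carbamate F2 as a mixture at the carbinol carbon. The second-generation Hoveyda–Grubbs catalyst (CH2Cl2, 40 °C) then closes the C5=C6 bond and should give 14 together with its C4 epimer tert-butyl N-[(1S,5R)-5-[[(tert-butyldiphenylsilyl)oxy]methyl]-5-hydroxy-2-oxocyclohex-3-en-1-yl]carbamate F3, which is removed by chromatography. The route is rejoined at 14.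

Step 21. Chlorination may stray to the trisubstituted alkene of the dienamide or to the tertiary alcohol, and the N-acylimine may be trapped by a nucleophile before it tautomerises. The fallback is a selenoxide elimination and sets out from 34. Excess LiN(SiMe3)2 (THF, −78 °C; the alkoxide and amidate form first) and PhSeBr give the α-phenylselanyl ketone (2E,4E,6R)-N-[(1S,5R,6R)-5-[[(tert-butyldiphenylsilyl)oxy]methyl]-5-hydroxy-2-oxo-3-(phenylselanyl)-7-oxabicyclo[4.1.0]heptan-3-yl]-4,6-dimethyldeca-2,4-dienamide F4. H2O2 and pyridine (CH2Cl2, 0 °C) oxidise it to the corresponding selenoxide F5, which undergoes syn elimination toward C3–H. The route is rejoined at 37.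

Step 24. The lithiated phosphonate may degrade the epoxy enone and the α-hydroxy aldehyde (ring-opening or cleavage by base) faster than it olefinates, and the new alkene may form with incomplete E selectivity. The fallback builds the triene before the enamide exists and sets out from 34. Bu4NF/AcOH gives the diol (2E,4E,6R)-N-[(1S,3S,5R,6R)-5-hydroxy-5-(hydroxymethyl)-2-oxo-7-oxabicyclo[4.1.0]heptan-3-yl]-4,6-dimethyldeca-2,4-dienamide F6. SO3·pyridine/DMSO gives the 5-formyl analogue, the aldehyde F7. Phosphonate 28 with LiN(SiMe3)2 gives the 5-[(1E,3E,5E)-7-(allyloxy)-7-oxohepta-1,3,5-trienyl] analogue, the allyl trienoate F8, on the less base-sensitive saturated epoxy ketone. t-BuOCl and then DABCO act through the N-chloro amide F9 and the N-acylimine F10 as in step 21. The route is rejoined at 40.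

Further compounds
F1 | step 8 | tert-butyl N-[(2S)-5-[(tert-butyldiphenylsilyl)oxy]-1-[methoxy(methyl)amino]-1,4-dioxopentan-2-yl]carbamate | CON(C)C(=O)[C@H](CC(=O)CO[Si](c1ccccc1)(c1ccccc1)C(C)(C)C)NC(=O)OC(C)(C)C
F2 | step 8 | tert-butyl N-[(4S)-6-[[(tert-butyldiphenylsilyl)oxy]methyl]-6-hydroxy-3-oxoocta-1,7-dien-4-yl]carbamate (both configurations at C6) | C=CC(=O)[C@H](CC(O)(CO[Si](c1ccccc1)(c1ccccc1)C(C)(C)C)C=C)NC(=O)OC(C)(C)C
F3 | step 8 | tert-butyl N-[(1S,5R)-5-[[(tert-butyldiphenylsilyl)oxy]methyl]-5-hydroxy-2-oxocyclohex-3-en-1-yl]carbamate (C4 epimer of 14) | CC(C)(C)OC(=O)N[C@H]1C[C@](O)(CO[Si](c2ccccc2)(c2ccccc2)C(C)(C)C)C=CC1=O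
F4 | step 21 | (2E,4E,6R)-N-[(1S,5R,6R)-5-[[(tert-butyldiphenylsilyl)oxy]methyl]-5-hydroxy-2-oxo-3-(phenylselanyl)-7-oxabicyclo[4.1.0]heptan-3-yl]-4,6-dimethyldeca-2,4-dienamide (either configuration at C3) | CCCC[C@@H](C)/C=C(C)/C=C/C(=O)NC1([Se]c3ccccc3)C[C@@](O)(CO[Si](c3ccccc3)(c3ccccc3)C(C)(C)C)[C@@H]2O[C@@H]2C1=O
F5 | step 21 | selenoxide of F4 | CCCC[C@@H](C)/C=C(C)/C=C/C(=O)NC1([Se](=O)c3ccccc3)C[C@@](O)(CO[Si](c3ccccc3)(c3ccccc3)C(C)(C)C)[C@@H]2O[C@@H]2C1=O
F6 | step 24 | (2E,4E,6R)-N-[(1S,3S,5R,6R)-5-hydroxy-5-(hydroxymethyl)-2-oxo-7-oxabicyclo[4.1.0]heptan-3-yl]-4,6-dimethyldeca-2,4-dienamide | CCCC[C@@H](C)/C=C(C)/C=C/C(=O)N[C@H]1C[C@@](O)(CO)[C@@H]2O[C@@H]2C1=O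
F7 | step 24 | (2E,4E,6R)-N-[(1S,3S,5S,6R)-5-formyl-5-hydroxy-2-oxo-7-oxabicyclo[4.1.0]heptan-3-yl]-4,6-dimethyldeca-2,4-dienamide | CCCC[C@@H](C)/C=C(C)/C=C/C(=O)N[C@H]1C[C@@](O)(C=O)[C@@H]2O[C@@H]2C1=O
F8 | step 24 | (2E,4E,6R)-N-[(1S,3S,5R,6R)-5-[(1E,3E,5E)-7-(allyloxy)-7-oxohepta-1,3,5-trienyl]-5-hydroxy-2-oxo-7-oxabicyclo[4.1.0]heptan-3-yl]-4,6-dimethyldeca-2,4-dienamide | CCCC[C@@H](C)/C=C(C)/C=C/C(=O)N[C@H]1C[C@@](O)(/C=C/C=C/C=C/C(=O)OCC=C)[C@@H]2O[C@@H]2C1=O
F9 | step 24 | N-chloro derivative of amide F8 | CCCC[C@@H](C)/C=C(C)/C=C/C(=O)N(Cl)[C@H]1C[C@@](O)(/C=C/C=C/C=C/C(=O)OCC=C)[C@@H]2O[C@@H]2C1=O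
F10 | step 24 | N-acylimine from F9 (C2=N) | CCCC[C@@H](C)/C=C(C)/C=C/C(=O)N=C1C[C@@](O)(/C=C/C=C/C=C/C(=O)OCC=C)[C@@H]2O[C@@H]2C1=O
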